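**Retrosynthetic overview**
1. Target 16 comes from removal of the two aryl allyl ethers of lactol 15. Lactol 15 (ring 1, C7–O–C9') is closed last from the C7–OH and the C9' aldehyde 14, which carries the Ca-derived stereocentre C8'.
2. Aldehyde 14 comes from imide 12. The THF ring 2 (C7'–O–C9) is closed early by cyclodehydration of the 1,4-diol 11. At that stage ring 1 is still open, so the C8/C8' trans arrangement is strain-free.
3. Diol 11 (four contiguous centres C7, C8, C8', C7') comes from two Mg-catalysed anti-aldol additions of allylvanillin 3 to an unsymmetrical succinyl bis-imide. The auxiliaries are chosen to make the two aldol halves mirror-related, which is what gives the trans-fused relative configuration.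
4. Bis-imide 8 comes from succinic anhydride and two Evans-type auxiliaries. The thiazolidinethione end becomes C9 and the oxazolidinone end becomes C9'.

**Assumption (one line):** The target SMILES is taken literally, as a trans-fused furofuran lactol (H-8 and H-8' anti; strained, and C8' can epimerise through the open hydroxy-aldehyde) with the drawn lactol anomer. The oxazolidinone enantiomer is assigned with the Evans Mg-chelate facial model (the (R)-oxazolidinone gives the 2S, 3R anti aryl-aldol unit).

---

**Step 1**
Reactants: 1 (vanillin); 2 (allyl bromide)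
Product: 3 (4-(allyloxy)-3-methoxybenzaldehyde)
Conditions: K2CO3, DMF, rt
Reagents that add atoms: allyl bromide (compound 2), C=CCBr
Why: Williamson O-allylation of the phenol. The allyl ether survives the aldol, hydride and oxidation steps and can be removed under neutral Pd(0) conditions at the end. No stereocentre is involved.

**Step 2**
Reactants: 4 (succinic anhydride); 5 ((4R)-4-benzyl-1,3-oxazolidin-2-one)
Product: 6 (4-[(4R)-4-benzyl-2-oxo-1,3-oxazolidin-3-yl]-4-oxobutanoic acid)
Conditions: n-BuLi, THF, –78 °C; then 4, –78 → 0 °C; aq. HCl work-up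
Reagents that add atoms: none
Why: The N-lithio oxazolidinone opens the anhydride by N-acylation (ring-opening acylation). This sets the auxiliary on the C9' end.

**Step 3**
Reactants: 6; 7 (4-benzyl-1,3-thiazolidine-2-thione, the enantiomer that delivers (2R,3S)-9)
Product: 8 (1-[(4R)-4-benzyl-2-oxo-1,3-oxazolidin-3-yl]-4-(4-benzyl-2-thioxo-1,3-thiazolidin-3-yl)butane-1,4-dione)
Conditions: EDCI, DMAP, CH2Cl2, 0 °C → rt
Reagents that add atoms: none
Why: Carbodiimide N-acylation of the thiazolidinethione N–H gives the unsymmetrical bis-imide. The choice of auxiliary sense (R at the oxazolidinone; at the thiazolidinethione, whichever delivers 9) is what produces the mirror-related aldol halves later.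

**Step 4**
Reactants: 8; 3
Product: 9 (4-benzyl-3-[(2R,3S)-2-{2-[(4R)-4-benzyl-2-oxo-1,3-oxazolidin-3-yl]-2-oxoethyl}-3-[4-(allyloxy)-3-methoxyphenyl]-3-(triethylsilyloxy)propanoyl]-1,3-thiazolidine-2-thione)
Conditions: MgBr2·OEt2 (10 mol%), Et3N (2 equiv), TESCl (2 equiv), EtOAc, rt; 3 (1.0 equiv)
Reagents that add atoms: triethylsilyl chloride, CC[Si](Cl)(CC)CC
Why: Mg-catalysed anti-aldol (Evans–Downey type). The thiazolidinethione imide enolises much faster than the oxazolidinone imide, so only the C9 end reacts. The chelated Z-enolate is attacked on the face opposite the chosen auxiliary's benzyl group, giving the 2,3-anti adduct and setting C8 (R in 9, S in the target) and C7 (S) in one step. The alcohol is trapped as the TES ether.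

**Step 5**
Reactants: 9
Product: 10 ((4R)-4-benzyl-3-[(3S,4S)-4-[4-(allyloxy)-3-methoxyphenyl]-3-(hydroxymethyl)-4-(triethylsilyloxy)butanoyl]-1,3-oxazolidin-2-one), plus recovered 7
Conditions: NaBH4, THF/H2O (4:1), 0 °C
Reagents that add atoms: none
Why: Hydride cleaves the more electrophilic thiazolidinethione imide to the primary alcohol C9–OH. The oxazolidinone imide, TES ether and allyl ethers survive, and C8 and C7 are untouched. C8 is no longer acidic, which prevents its epimerisation in the next aldol.

**Step 6**
Reactants: 10; 3
Product: 11 ((4R)-4-benzyl-3-{(2S,3S,4S)-4-[4-(allyloxy)-3-methoxyphenyl]-2-[(R)-[4-(allyloxy)-3-methoxyphenyl](hydroxy)methyl]-3-(hydroxymethyl)-4-(triethylsilyloxy)butanoyl}-1,3-oxazolidin-2-one)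
Conditions: MgCl2 (10 mol%), Et3N (2 equiv), TMSCl (3 equiv), EtOAc, rt; 3 (1.5 equiv); then 1% citric acid, MeOH, 0 °C
Reagents that add atoms: none (TMSCl only protects C9–OH and the new C7'–OH transiently and is removed in the work-up)
Why: Proposed new method: the Mg(II)/TMSCl manifold gives the chelated Z-enolate of the oxazolidinone imide at C8', the (R)-benzyl group blocks one face, and the aryl aldehyde adds through the anti-selective manifold to set C8' (S) and C7' (R). The new element is applying this manifold to an α-branched imide that already carries a β-silyloxy stereocentre, and to an electron-rich aryl aldehyde. The two aldol halves are mirror-related, which is the relationship that leads to the trans-fused ring system. The closest known reaction is the MgCl2-catalysed anti-aldol of N-acyloxazolidinones with aldehydes.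

**Step 7**
Reactants: 11
Product: 12 ((4R)-4-benzyl-3-{[(2R,3S,4S)-2-[4-(allyloxy)-3-methoxyphenyl]-4-{(S)-[4-(allyloxy)-3-methoxyphenyl](triethylsilyloxy)methyl}oxolan-3-yl]carbonyl}-1,3-oxazolidin-2-one)
Conditions: ADDP, PBu3, toluene, 0 → 60 °C
Reagents that add atoms: none
Why: Intramolecular Mitsunobu-type cyclodehydration. The primary C9–OH is activated, and the C7'–OH closes the THF by 5-exo-tet attack on the CH2 carbon. The C7'–O bond is never broken, so C7' keeps its configuration. C8 and C8' are set by the aldols, and ring 1 is still open, so the trans-3,4 THF forms without strain.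

**Step 8**
Reactants: 12
Product: 13 (((2R,3R,4S)-2-[4-(allyloxy)-3-methoxyphenyl]-4-{(S)-[4-(allyloxy)-3-methoxyphenyl](triethylsilyloxy)methyl}oxolan-3-yl)methanol), plus recovered 5
Conditions: LiBH4, H2O (1 equiv), Et2O, 0 °C
Reagents that add atoms: none
Why: Reductive cleavage of the N-acyloxazolidinone (Penning-type) gives the primary alcohol C9'–OH. The auxiliary is recovered and no stereocentre is changed.

**Step 9**
Reactants: 13
Product: 14 ((2R,3S,4S)-2-[4-(allyloxy)-3-methoxyphenyl]-4-{(S)-[4-(allyloxy)-3-methoxyphenyl](triethylsilyloxy)methyl}oxolane-3-carbaldehyde)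
Conditions: Dess–Martin periodinane, NaHCO3, CH2Cl2, 0 °C
Reagents that add atoms: none
Why: Buffered, non-basic oxidation of the primary alcohol stops at the aldehyde and minimises enolisation at the α-centre C8'.

**Step 10**
Reactants: 14
Product: 15 (bis-O-allyl derivative of the target, lactol)
Conditions: HF·pyridine, pyridine, THF, 0 °C → rt
Reagents that add atoms: none
Why: Buffered desilylation frees the C7–OH, which adds to the C9' aldehyde to close ring 1 as the hemiacetal (intramolecular hemiacetalisation). No stereocentre is touched. The lactol carbon equilibrates through the open hydroxy-aldehyde, and the drawn anomer is assumed.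

**Step 11**
Reactants: 15
Product: 16 (target)
Conditions: Pd(PPh3)4 (5 mol%), dimedone (5 equiv), THF, rt
Reagents that add atoms: none
Why: Tsuji–Trost-type π-allyl transfer from the two aryl allyl ethers to dimedone under neutral conditions. The benzylic ether, lactol and all five stereocentres survive.

---

**Compound list**

| No. | Name | SMILES | Role |
|---|---|---|---|
| 1 | vanillin | `COc1cc(C=O)ccc1O` | starting material |
| 2 | allyl bromide | `C=CCBr` | starting material |
| 3 | 4-(allyloxy)-3-methoxybenzaldehyde | `COc1cc(C=O)ccc1OCC=C` | intermediate |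
| 4 | succinic anhydride | `O=C1CCC(=O)O1` | starting material |
| 5 | (4R)-4-benzyl-1,3-oxazolidin-2-one | `O=C1N[C@H](Cc2ccccc2)CO1` | starting material |
| 6 | 4-[(4R)-4-benzyl-2-oxo-1,3-oxazolidin-3-yl]-4-oxobutanoic acid | `OC(=O)CCC(=O)N1[C@H](Cc2ccccc2)COC1=O` | intermediate |
| 7 | 4-benzyl-1,3-thiazolidine-2-thione (hand of this auxiliary not drawn in 7–9) | `S=C1NC(Cc2ccccc2)CS1` | starting material |
| 8 | unsymmetrical succinyl bis-imide (thiazolidinethione / R-oxazolidinone) | `O=C(CCC(=O)N1C(Cc2ccccc2)CSC1=S)N1[C@H](Cc2ccccc2)COC1=O` | intermediate |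
| 9 | C7/C8 anti-aldol adduct, C7-O-TES | `O=C(N1[C@H](Cc2ccccc2)COC1=O)C[C@H]([C@H](O[Si](CC)(CC)CC)c1ccc(OCC=C)c(OC)c1)C(=O)N1C(Cc2ccccc2)CSC1=S` | intermediate |
| 10 | C9 primary alcohol, oxazolidinone imide | `O=C(N1[C@H](Cc2ccccc2)COC1=O)C[C@H]([C@H](O[Si](CC)(CC)CC)c1ccc(OCC=C)c(OC)c1)CO` | intermediate |
| 11 | 1,4-diol (C9-OH, C7'-OH), C7-O-TES, imide | `O=C(N1[C@H](Cc2ccccc2)COC1=O)[C@H]([C@@H](O)c1ccc(OCC=C)c(OC)c1)[C@@H](CO)[C@H](O[Si](CC)(CC)CC)c1ccc(OCC=C)c(OC)c1` | intermediate |
| 12 | 2-aryl-3,4-trans-THF imide (ring 2 formed) | `CC[Si](CC)(CC)O[C@H](c1ccc(OCC=C)c(OC)c1)[C@@H]2CO[C@@H](c1ccc(OCC=C)c(OC)c1)[C@H]2C(=O)N1[C@H](Cc2ccccc2)COC1=O` | intermediate |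
| 13 | THF-3-methanol | `CC[Si](CC)(CC)O[C@H](c1ccc(OCC=C)c(OC)c1)[C@@H]2CO[C@@H](c1ccc(OCC=C)c(OC)c1)[C@H]2CO` | intermediate |
| 14 | THF-3-carbaldehyde | `CC[Si](CC)(CC)O[C@H](c1ccc(OCC=C)c(OC)c1)[C@@H]2CO[C@@H](c1ccc(OCC=C)c(OC)c1)[C@H]2C=O` | intermediate |
| 15 | bis-O-allyl derivative of the target (lactol) | `COc1cc([C@H]2O[C@@H](O)[C@H]3[C@H]2CO[C@H]3c2ccc(OCC=C)c(OC)c2)ccc1OCC=C` | intermediate |
| 16 | target | `COc1cc([C@H]2O[C@@H](O)[C@H]3[C@H]2CO[C@H]3c2ccc(O)c(OC)c2)ccc1O` | target |

**Total steps:** 11.
**Longest linear sequence:** 10 steps (4 → 6 → 8 → 9 → 10 → 11 → 12 → 13 → 14 → 15 → 16). Step 1, making 3 from 1, is a short convergent branch.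

**Three steps most likely to fail**
1. **Step 6 (the proposed new step).** The second anti-aldol may be sluggish with an α-branched imide and an electron-rich aldehyde, or the auxiliary and substrate may be mismatched.
   - Fallback: use known Evans syn-aldol chemistry (Bu2BOTf, Et3N) at the oxazolidinone end.
   - Oxidise the syn carbinol (Dess–Martin) to the β-keto imide, then reduce it with Noyori Ru-TsDPEN transfer hydrogenation (HCO2H/Et3N). Catalyst control with dynamic epimerisation at C8' delivers the anti C8'/C7' pair.
2. **Step 10.** The trans-fused lactol is strained. The open hydroxy-aldehyde can epimerise at C8' to the more stable cis-fused lactol, or simply stay open.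
   - Fallback: remove the TES group from 13, oxidise the diol to the lactone (TEMPO, PhI(OAc)2), and reduce at –78 °C with DIBAL. This avoids the enolisable aldehyde.
3. **Step 7.** The secondary electron-rich benzylic alcohol may ionise or eliminate, and the imide carbonyl may trap the activated C9.
   - Fallback: convert the primary alcohol selectively to the iodide (PPh3, I2, imidazole) and close the ring with Ag2O. This is a silver-assisted SN2 closure with no alkoxide, so there is no retro-aldol and no carbocation.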